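**Retrosynthetic overview**
1. The last skeletal bond is the benzoate C(=O)–O bond between ring C and the 3-hydroxybutanoate unit: Mitsunobu inversion joins ring C acid 23 to the (S)-3-hydroxybutanoate 32 of the ring A alcohol; acid hydrolysis (dioxolane, silyl ether) and hydrogenolysis of four benzyl ethers finish.
2. The route rests on ring C, a benzene with the carboxyl at C1, oxygen at C2 and C4, hydrogen at C3 and C5 and the 4-hydroxy-2-oxopentyl chain at C6. Arene C1, C2, C3 and C6 are C5, C4, C3 and C6 of 2-pyrone-5-carboxylate 14, and arene C4–C5 with the C4 oxygen are the two carbons of ketene acetal 17. A [4+2] addition, loss of CO2 and loss of Me3SiOH give the arene.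
3. Pyrone 14 comes from diallyl acetonedicarboxylate 10, C-acylated with the ketal-masked (R)-5-silyloxy-3-oxohexanoyl unit 8 (from methyl (R)-3-hydroxybutanoate), then lactonised and O-benzylated. The ester is allyl so that the acid can be freed while every phenol stays benzylated for the coupling.
4. Fragment 32: the 3,5-bis(benzyloxy)phenyl Grignard reagent opens (R)-propylene oxide; esterification with (S)-3-silyloxybutanoic acid and desilylation follow.
5. Ring order: 2-pyrone ring (step 8), then ring C by cycloaddition and aromatisation (step 11); ring A is bought as the aryl bromide.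

Key step: step 11

Remark: all three stereocentres of the target are (R) by CIP analysis; both enantiomers of methyl 3-hydroxybutanoate, (R)-propylene oxide and 1,3-bis(benzyloxy)-5-bromobenzene are taken as commercial. Keto forms drawn for β-dicarbonyl compounds stand for their tautomer mixtures. TBS = tert-butyldimethylsilyl, Bn = benzyl.

**Route**

Step 1
Reactants: 1 methyl (R)-3-hydroxybutanoate
Product: 2 methyl (R)-3-[(tert-butyldimethylsilyl)oxy]butanoate
Conditions: TBSCl, imidazole, DMF, 0 °C to rt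
Reagents that add atoms: tert-butyldimethylsilyl chloride, CC(C)(C)[Si](C)(C)Cl
Why: Imidazole-promoted silylation of a secondary alcohol (silyl ether protection) leaves the (R) centre untouched and masks the hydroxyl for the enolate, Lewis acid and Mitsunobu steps ahead.

Step 2
Reactants: 2 methyl (R)-3-(TBS-oxy)butanoate
Product: 3 (R)-3-[(tert-butyldimethylsilyl)oxy]butanoic acid
Conditions: LiOH·H2O, THF/MeOH/H2O, 0 °C to rt; cold 1 M HCl to pH 3
Reagents that add atoms: lithium hydroxide, [Li+].[OH-]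
Why: Saponification of an unhindered methyl ester, in which the poor silyloxide leaving group keeps β-elimination slow.

Step 3
Reactants: 3 (R)-3-(TBS-oxy)butanoic acid
Product: 6 ethyl (R)-5-[(tert-butyldimethylsilyl)oxy]-3-oxohexanoate, via acyl imidazolide 4 (not isolated), via acylmalonate half-ester 5 (not isolated)
Conditions: CDI, THF, rt; then Mg(O2CCH2CO2Et)2, THF, rt to 40 °C; cold 0.5 M HCl work-up
Reagents that add atoms: magnesium bis(monoethyl malonate), CCOC(=O)CC(=O)[O-].CCOC(=O)CC(=O)[O-].[Mg+2]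
Why: Masamune–Brooks two-carbon homologation, in which the magnesium malonate enolate is C-acylated by the imidazolide and the acylmalonate loses CO2 on acidification, without touching the silyl ether or the stereocentre.

Step 4
Reactants: 6 ethyl (R)-5-(TBS-oxy)-3-oxohexanoate
Product: 7 ethyl 2-[2-[(R)-2-[(tert-butyldimethylsilyl)oxy]propyl]-1,3-dioxolan-2-yl]acetate
Conditions: (Me3SiOCH2)2, TMSOTf (5 mol%), CH2Cl2, −78 to −20 °C; pyridine quench
Reagents that add atoms: 1,2-bis(trimethylsilyloxy)ethane, C[Si](C)(C)OCCO[Si](C)(C)C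
Why: Noyori ketalisation turns the ketone into the dioxolane under aprotic low-temperature conditions that a TBS ether tolerates, driven by formation of hexamethyldisiloxane.

Step 5
Reactants: 7 ethyl dioxolanyl acetate
Product: 8 2-[2-[(R)-2-[(tert-butyldimethylsilyl)oxy]propyl]-1,3-dioxolan-2-yl]acetic acid
Conditions: LiOH·H2O, THF/EtOH/H2O, rt; cold 0.5 M HCl to pH 4 with rapid extraction
Reagents that add atoms: lithium hydroxide, [Li+].[OH-]
Why: Saponification of a β,β-dialkoxy ester is clean in base, and the dioxolane survives brief contact with cold weak acid.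

Step 6
Reactants: 9 dimethyl 1,3-acetonedicarboxylate
Product: 10 diallyl 1,3-acetonedicarboxylate
Conditions: allyl alcohol (excess), DMAP (cat.), toluene, reflux, MeOH distilled off
Reagents that add atoms: allyl alcohol, C=CCO
Why: Transesterification of a β-keto ester, driven by removal of methanol, installs the ester that zerovalent palladium can later cleave beside benzyl ethers.

Step 7
Reactants: 8 dioxolanyl acetic acid; 10 diallyl 1,3-acetonedicarboxylate
Product: 12 diallyl 2-[2-[2-[(R)-2-[(tert-butyldimethylsilyl)oxy]propyl]-1,3-dioxolan-2-yl]acetyl]-3-oxopentanedioate, via acid chloride 11 (not isolated)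
Conditions: 8, 1-chloro-N,N,2-trimethylprop-1-en-1-amine, CH2Cl2, 0 °C to rt; then added to 10, MgCl2, pyridine, CH2Cl2, 0 °C to rt; cold aq. citric acid work-up
Reagents that add atoms: none
Why: C-acylation of a magnesium-chelated 1,3-dicarbonyl enolate by an acid chloride (Rathke conditions), the acid chloride being made with the neutral Ghosez reagent so that ketal and silyl ether never meet HCl.

Step 8
Reactants: 12 acylated diallyl acetonedicarboxylate
Product: 13 allyl 4-hydroxy-6-[[2-[(R)-2-[(tert-butyldimethylsilyl)oxy]propyl]-1,3-dioxolan-2-yl]methyl]-2-oxo-2H-pyran-5-carboxylate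
Conditions: DBU, toluene, 60 °C; cold aq. citric acid work-up
Reagents that add atoms: none
Why: Base-mediated lactonisation of a 3,5-dioxo ester, in which the enol oxygen of the new acyl ketone attacks the distal allyl ester (6-exo-trig, loss of allyl alcohol), is the only six-membered closure open to 12 and gives the 4-hydroxy-2-pyrone.

Step 9
Reactants: 13 allyl 4-hydroxy-2-pyrone-5-carboxylate
Product: 14 allyl 4-(benzyloxy)-6-[[2-[(R)-2-[(tert-butyldimethylsilyl)oxy]propyl]-1,3-dioxolan-2-yl]methyl]-2-oxo-2H-pyran-5-carboxylate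
Conditions: BnOH, PPh3, DIAD, THF, 0 °C to rt
Reagents that add atoms: benzyl alcohol, OCc1ccccc1
Why: Mitsunobu O-alkylation of the acidic 4-hydroxy-2-pyrone (a vinylogous acid) gives the 4-alkoxy-2-pyrone under neutral conditions, which avoids C3-benzylation and base-induced opening of the dioxolane.

Step 10
Reactants: 15 trimethylsilyl acetate
Product: 17 1,1-bis(trimethylsilyloxy)ethene, via lithium enolate 16 (not isolated)
Conditions: LiN(iPr)2, THF, −78 °C; TMSCl, −78 °C to rt; distillation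
Reagents that add atoms: chlorotrimethylsilane, C[Si](C)(C)Cl
Why: Kinetic enolisation of the silyl ester and O-silylation of the enolate is the standard preparation of a ketene bis(silyl) acetal.

Step 11
Reactants: 14 allyl 4-(benzyloxy)-2-pyrone-5-carboxylate; 17 1,1-bis(trimethylsilyloxy)ethene
Product: 21 allyl 2-(benzyloxy)-4-hydroxy-6-[[2-[(R)-2-[(tert-butyldimethylsilyl)oxy]propyl]-1,3-dioxolan-2-yl]methyl]benzoate, via bicyclic lactone 18 (not isolated), via cyclohexadiene ketal 19 (not isolated), via aryl trimethylsilyl ether 20 (not isolated)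
Conditions: 17 (5 equiv), toluene, sealed tube, 120 °C; then THF/0.5 M aq. citric acid, rt
Reagents that add atoms: none
Why: The pyrone diene C3=C4–C5=C6, made electron-poor by the C5 ester and the lactone carbonyl, takes up the electron-rich alkene of 17 in an inverse-electron-demand [4+2] addition (probably asynchronous, the CH2 of 17 bonding first to C6 to give a dienolate/silyloxycarbenium zwitterion that closes at C3) to give bicyclic lactone 18; retro-[4+2] loss of CO2 gives cyclohexadiene 19, 1,2-elimination of Me3SiOH aromatises it to 20, and aqueous citric acid cleaves the labile aryl O–Si bond to phenol 21. The closest known reaction is the Diels–Alder/decarboxylation/aromatisation of 2-pyrone-5-carboxylates (coumalates and their 4,6-disubstituted congeners) with ketene acetals to 4-alkoxybenzoates. Ring C is closed by an intermolecular [4+2] annulation that forms two ring bonds at once (arene C5–C6 and C3–C4), so the six-membered carbocycle is complete before CO2 leaves. No lasting stereocentre is created: the two bridgehead centres of 18 vanish on aromatisation and the (R) silyloxy centre in the side chain is remote from every bond change. The step needs one regiochemistry, acetal carbon to pyrone C3 and CH2 to pyrone C6, and the substrate secures it because C6 is the β-carbon of the C5 acrylate unit and the δ-terminus of the dienyl lactone, whereas C4 is deactivated by its benzyloxy donor and C3 is the nucleophilic α-carbon. The 4-benzyloxy group and the fully substituted C6 slow the addition, which is why excess 17 and heat in a sealed tube are used.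

Step 12
Reactants: 21 allyl 2-(benzyloxy)-4-hydroxybenzoate
Product: 22 allyl 2,4-bis(benzyloxy)-6-[[2-[(R)-2-[(tert-butyldimethylsilyl)oxy]propyl]-1,3-dioxolan-2-yl]methyl]benzoate
Conditions: BnBr, K2CO3, DMF, rt
Reagents that add atoms: benzyl bromide, BrCc1ccccc1
Why: Williamson etherification of the only free phenol (para to the ester, hence acidic) protects O4 as the same benzyl ether as O2, so that no phenol competes in the later Mitsunobu coupling.

Step 13
Reactants: 22 allyl 2,4-bis(benzyloxy)benzoate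
Product: 23 2,4-bis(benzyloxy)-6-[[2-[(R)-2-[(tert-butyldimethylsilyl)oxy]propyl]-1,3-dioxolan-2-yl]methyl]benzoic acid
Conditions: Pd(PPh3)4 (5 mol%), morpholine, THF, rt; NaH2PO4 buffer (pH 4) work-up
Reagents that add atoms: none
Why: Tsuji–Trost deallylation, in which zerovalent palladium ionises the allyl ester to a π-allyl complex that morpholine captures, frees the hindered acid under neutral conditions without touching benzyl ethers, ketal or silyl ether.

Step 14
Reactants: 24 1,3-bis(benzyloxy)-5-bromobenzene; 25 (R)-propylene oxide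
Product: 27 (R)-1-[3,5-bis(benzyloxy)phenyl]propan-2-ol, via aryl Grignard reagent 26 (not isolated)
Conditions: Mg, THF, reflux; then CuI (10 mol%), 25, THF, −30 to 0 °C; sat. aq. NH4Cl
Reagents that add atoms: none
Why: Copper-catalysed Grignard opening of a terminal epoxide takes place at the unsubstituted carbon, so the C–O stereocentre of (R)-propylene oxide passes unchanged into the (R)-alcohol.

Step 15
Reactants: 28 methyl (S)-3-hydroxybutanoate
Product: 29 methyl (S)-3-[(tert-butyldimethylsilyl)oxy]butanoate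
Conditions: TBSCl, imidazole, DMF, 0 °C to rt
Reagents that add atoms: tert-butyldimethylsilyl chloride, CC(C)(C)[Si](C)(C)Cl
Why: Silyl ether protection of the secondary alcohol as in step 1, with the (S) centre untouched.

Step 16
Reactants: 29 methyl (S)-3-(TBS-oxy)butanoate
Product: 30 (S)-3-[(tert-butyldimethylsilyl)oxy]butanoic acid
Conditions: LiOH·H2O, THF/MeOH/H2O, 0 °C to rt; cold 1 M HCl to pH 3
Reagents that add atoms: lithium hydroxide, [Li+].[OH-]
Why: Saponification as in step 2.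

Step 17
Reactants: 27 (R)-1-[3,5-bis(benzyloxy)phenyl]propan-2-ol; 30 (S)-3-(TBS-oxy)butanoic acid
Product: 31 (R)-1-[3,5-bis(benzyloxy)phenyl]propan-2-yl (S)-3-[(tert-butyldimethylsilyl)oxy]butanoate
Conditions: EDC·HCl, DMAP, CH2Cl2, 0 °C to rt
Reagents that add atoms: none
Why: Steglich esterification of an unhindered aliphatic acid with a secondary alcohol forms the ester at the acyl carbon, so both stereocentres are retained.

Step 18
Reactants: 31 silyl-protected diester fragment
Product: 32 (R)-1-[3,5-bis(benzyloxy)phenyl]propan-2-yl (S)-3-hydroxybutanoate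
Conditions: HF·pyridine, THF, 0 °C to rt
Reagents that add atoms: none
Why: Fluoride cleavage of the silyl ether under buffered acidic conditions avoids base-induced retro-aldol or elimination of the β-hydroxy ester and leaves the benzyl ethers intact.

Step 19
Reactants: 23 ring C acid; 32 (S)-hydroxy ester of the ring A alcohol
Product: 33 (R)-4-[[(R)-1-[3,5-bis(benzyloxy)phenyl]propan-2-yl]oxy]-4-oxobutan-2-yl 2,4-bis(benzyloxy)-6-[[2-[(R)-2-[(tert-butyldimethylsilyl)oxy]propyl]-1,3-dioxolan-2-yl]methyl]benzoate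
Conditions: PPh3, DIAD, toluene, 0 °C to rt
Reagents that add atoms: none
Why: Mitsunobu esterification, in which the carboxylate of 23 displaces the oxyphosphonium of the secondary alcohol by SN2, inverts the (S) carbinol centre to the (R) acyloxy centre of the target and avoids acylation at the hindered carbonyl of a 2,6-disubstituted benzoic acid.

Step 20
Reactants: 33 fully protected triester
Product: 34 (R)-4-[[(R)-1-[3,5-bis(benzyloxy)phenyl]propan-2-yl]oxy]-4-oxobutan-2-yl 2,4-bis(benzyloxy)-6-[(R)-4-hydroxy-2-oxopentyl]benzoate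
Conditions: 2 M aq. HCl, THF, rt
Reagents that add atoms: water, O
Why: Acid hydrolysis removes the dioxolane (the ketone oxygen comes from water) and the secondary silyl ether in one operation, while the two secondary esters and the benzyl ethers are stable to dilute acid at room temperature.

Step 21
Reactants: 34 tetra-O-benzyl hansforester K
Product: 35 hansforester K
Conditions: H2 (1 atm), Pd/C (10% palladium on carbon), EtOAc/EtOH, rt
Reagents that add atoms: none
Why: Hydrogenolysis of four aryl benzyl ethers is neutral; no ester C–O bond is benzylic and the aliphatic ketone is not reduced, so the three (R) centres are untouched.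

**Compound list**
1 | methyl (R)-3-hydroxybutanoate | COC(=O)C[C@@H](C)O | starting material
2 | methyl (R)-3-[(tert-butyldimethylsilyl)oxy]butanoate | COC(=O)C[C@@H](C)O[Si](C)(C)C(C)(C)C | intermediate
3 | (R)-3-[(tert-butyldimethylsilyl)oxy]butanoic acid | OC(=O)C[C@@H](C)O[Si](C)(C)C(C)(C)C | intermediate
4 | 1-[(R)-3-[(tert-butyldimethylsilyl)oxy]butanoyl]-1H-imidazole | O=C(C[C@@H](C)O[Si](C)(C)C(C)(C)C)n1ccnc1 | intermediate
5 | (5R)-5-[(tert-butyldimethylsilyl)oxy]-2-(ethoxycarbonyl)-3-oxohexanoic acid (magnesium salt in the flask, C2 labile) | CCOC(=O)C(C(=O)O)C(=O)C[C@@H](C)O[Si](C)(C)C(C)(C)C | intermediate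
6 | ethyl (R)-5-[(tert-butyldimethylsilyl)oxy]-3-oxohexanoate | CCOC(=O)CC(=O)C[C@@H](C)O[Si](C)(C)C(C)(C)C | intermediate
7 | ethyl 2-[2-[(R)-2-[(tert-butyldimethylsilyl)oxy]propyl]-1,3-dioxolan-2-yl]acetate | CCOC(=O)CC1(C[C@@H](C)O[Si](C)(C)C(C)(C)C)OCCO1 | intermediate
8 | 2-[2-[(R)-2-[(tert-butyldimethylsilyl)oxy]propyl]-1,3-dioxolan-2-yl]acetic acid | OC(=O)CC1(C[C@@H](C)O[Si](C)(C)C(C)(C)C)OCCO1 | intermediate
9 | dimethyl 1,3-acetonedicarboxylate | COC(=O)CC(=O)CC(=O)OC | starting material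
10 | diallyl 1,3-acetonedicarboxylate | C=CCOC(=O)CC(=O)CC(=O)OCC=C | intermediate
11 | 2-[2-[(R)-2-[(tert-butyldimethylsilyl)oxy]propyl]-1,3-dioxolan-2-yl]acetyl chloride | O=C(Cl)CC1(C[C@@H](C)O[Si](C)(C)C(C)(C)C)OCCO1 | intermediate
12 | diallyl 2-[2-[2-[(R)-2-[(tert-butyldimethylsilyl)oxy]propyl]-1,3-dioxolan-2-yl]acetyl]-3-oxopentanedioate (C2 labile) | C=CCOC(=O)CC(=O)C(C(=O)OCC=C)C(=O)CC1(C[C@@H](C)O[Si](C)(C)C(C)(C)C)OCCO1 | intermediate
13 | allyl 4-hydroxy-6-[[2-[(R)-2-[(tert-butyldimethylsilyl)oxy]propyl]-1,3-dioxolan-2-yl]methyl]-2-oxo-2H-pyran-5-carboxylate | C=CCOC(=O)C1=C(CC2(C[C@@H](C)O[Si](C)(C)C(C)(C)C)OCCO2)OC(=O)C=C1O | intermediate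
14 | allyl 4-(benzyloxy)-6-[[2-[(R)-2-[(tert-butyldimethylsilyl)oxy]propyl]-1,3-dioxolan-2-yl]methyl]-2-oxo-2H-pyran-5-carboxylate | C=CCOC(=O)C1=C(CC2(C[C@@H](C)O[Si](C)(C)C(C)(C)C)OCCO2)OC(=O)C=C1OCc1ccccc1 | intermediate
15 | trimethylsilyl acetate | CC(=O)O[Si](C)(C)C | starting material
16 | lithium 1-(trimethylsilyloxy)ethen-1-olate | [Li+].C=C([O-])O[Si](C)(C)C | intermediate
17 | 1,1-bis(trimethylsilyloxy)ethene | C=C(O[Si](C)(C)C)O[Si](C)(C)C | intermediate
18 | allyl 5-(benzyloxy)-1-[[2-[(R)-2-[(tert-butyldimethylsilyl)oxy]propyl]-1,3-dioxolan-2-yl]methyl]-3-oxo-8,8-bis(trimethylsilyloxy)-2-oxabicyclo[2.2.2]oct-5-ene-6-carboxylate (both bridgehead diastereomers) | O=C1OC2(CC3(C[C@@H](C)O[Si](C)(C)C(C)(C)C)OCCO3)CC(O[Si](C)(C)C)(O[Si](C)(C)C)C1C(OCc1ccccc1)=C2C(=O)OCC=C | intermediate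
19 | allyl 6-(benzyloxy)-2-[[2-[(R)-2-[(tert-butyldimethylsilyl)oxy]propyl]-1,3-dioxolan-2-yl]methyl]-4,4-bis(trimethylsilyloxy)cyclohexa-1,5-diene-1-carboxylate | C=CCOC(=O)C1=C(CC2(C[C@@H](C)O[Si](C)(C)C(C)(C)C)OCCO2)CC(O[Si](C)(C)C)(O[Si](C)(C)C)C=C1OCc1ccccc1 | intermediate
20 | allyl 2-(benzyloxy)-6-[[2-[(R)-2-[(tert-butyldimethylsilyl)oxy]propyl]-1,3-dioxolan-2-yl]methyl]-4-(trimethylsilyloxy)benzoate | C=CCOC(=O)c1c(OCc2ccccc2)cc(O[Si](C)(C)C)cc1CC1(C[C@@H](C)O[Si](C)(C)C(C)(C)C)OCCO1 | intermediate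
21 | allyl 2-(benzyloxy)-4-hydroxy-6-[[2-[(R)-2-[(tert-butyldimethylsilyl)oxy]propyl]-1,3-dioxolan-2-yl]methyl]benzoate | C=CCOC(=O)c1c(OCc2ccccc2)cc(O)cc1CC1(C[C@@H](C)O[Si](C)(C)C(C)(C)C)OCCO1 | intermediate
22 | allyl 2,4-bis(benzyloxy)-6-[[2-[(R)-2-[(tert-butyldimethylsilyl)oxy]propyl]-1,3-dioxolan-2-yl]methyl]benzoate | C=CCOC(=O)c1c(OCc2ccccc2)cc(OCc2ccccc2)cc1CC1(C[C@@H](C)O[Si](C)(C)C(C)(C)C)OCCO1 | intermediate
23 | 2,4-bis(benzyloxy)-6-[[2-[(R)-2-[(tert-butyldimethylsilyl)oxy]propyl]-1,3-dioxolan-2-yl]methyl]benzoic acid | OC(=O)c1c(OCc2ccccc2)cc(OCc2ccccc2)cc1CC1(C[C@@H](C)O[Si](C)(C)C(C)(C)C)OCCO1 | intermediate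
24 | 1,3-bis(benzyloxy)-5-bromobenzene | Brc1cc(OCc2ccccc2)cc(OCc2ccccc2)c1 | starting material
25 | (R)-propylene oxide | C[C@@H]1CO1 | starting material
26 | [3,5-bis(benzyloxy)phenyl]magnesium bromide | Br[Mg]c1cc(OCc2ccccc2)cc(OCc2ccccc2)c1 | intermediate
27 | (R)-1-[3,5-bis(benzyloxy)phenyl]propan-2-ol | C[C@@H](O)Cc1cc(OCc2ccccc2)cc(OCc2ccccc2)c1 | intermediate
28 | methyl (S)-3-hydroxybutanoate | COC(=O)C[C@H](C)O | starting material
29 | methyl (S)-3-[(tert-butyldimethylsilyl)oxy]butanoate | COC(=O)C[C@H](C)O[Si](C)(C)C(C)(C)C | intermediate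
30 | (S)-3-[(tert-butyldimethylsilyl)oxy]butanoic acid | OC(=O)C[C@H](C)O[Si](C)(C)C(C)(C)C | intermediate
31 | (R)-1-[3,5-bis(benzyloxy)phenyl]propan-2-yl (S)-3-[(tert-butyldimethylsilyl)oxy]butanoate | C[C@H](Cc1cc(OCc2ccccc2)cc(OCc2ccccc2)c1)OC(=O)C[C@H](C)O[Si](C)(C)C(C)(C)C | intermediate
32 | (R)-1-[3,5-bis(benzyloxy)phenyl]propan-2-yl (S)-3-hydroxybutanoate | C[C@H](Cc1cc(OCc2ccccc2)cc(OCc2ccccc2)c1)OC(=O)C[C@H](C)O | intermediate
33 | (R)-4-[[(R)-1-[3,5-bis(benzyloxy)phenyl]propan-2-yl]oxy]-4-oxobutan-2-yl 2,4-bis(benzyloxy)-6-[[2-[(R)-2-[(tert-butyldimethylsilyl)oxy]propyl]-1,3-dioxolan-2-yl]methyl]benzoate | C[C@H](Cc1cc(OCc2ccccc2)cc(OCc2ccccc2)c1)OC(=O)C[C@@H](C)OC(=O)c1c(OCc2ccccc2)cc(OCc2ccccc2)cc1CC1(C[C@@H](C)O[Si](C)(C)C(C)(C)C)OCCO1 | intermediate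
34 | (R)-4-[[(R)-1-[3,5-bis(benzyloxy)phenyl]propan-2-yl]oxy]-4-oxobutan-2-yl 2,4-bis(benzyloxy)-6-[(R)-4-hydroxy-2-oxopentyl]benzoate | C[C@H](Cc1cc(OCc2ccccc2)cc(OCc2ccccc2)c1)OC(=O)C[C@@H](C)OC(=O)c1c(OCc2ccccc2)cc(OCc2ccccc2)cc1CC(=O)C[C@@H](C)O | intermediate
35 | hansforester K, (R)-4-[[(R)-1-(3,5-dihydroxyphenyl)propan-2-yl]oxy]-4-oxobutan-2-yl 2,4-dihydroxy-6-[(R)-4-hydroxy-2-oxopentyl]benzoate | C[C@H](Cc1cc(O)cc(O)c1)OC(=O)C[C@@H](C)OC(=O)c1c(O)cc(O)cc1CC(=O)C[C@@H](C)O | target

**Step count and risks**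

Total step count: 21. Longest linear sequence: 14 steps (steps 1–5, 7–9, 11–13, 19–21).

Steps most likely to fail:

1. Step 11. The cycloaddition may be too slow at the fully substituted C6, which is flanked by a neopentyl-like ketal carbon, on a diene deactivated by the benzyloxy donor. Thermal O-to-C silyl migration of 17, or conjugate addition with silyl transfer and no ring closure, could then outrun arene formation. The fallback builds ring C by polyketide-type aldol aromatisation; it sets out from acid chloride 11 (made from 8 as in step 7) and returns at 22. 2,2-Dimethyl-6-(2-oxopropyl)-4H-1,3-dioxin-4-one F1 is made from commercial 2,2,6-trimethyl-4H-1,3-dioxin-4-one with LiN(iPr)2 and acetyl chloride. Its dianion (2 equiv LiN(iPr)2, THF, −78 °C) is C-acylated at the terminal carbon with 11 to give 6-[5-[2-[(R)-2-[(tert-butyldimethylsilyl)oxy]propyl]-1,3-dioxolan-2-yl]-2,4-dioxopentyl]-2,2-dimethyl-4H-1,3-dioxin-4-one F2. Heating F2 with allyl alcohol in toluene at 110 °C releases acetone and an acylketene, which is trapped as allyl 8-[2-[(R)-2-[(tert-butyldimethylsilyl)oxy]propyl]-1,3-dioxolan-2-yl]-3,5,7-trioxooctanoate F3. Cs2CO3 in iPrOH/CH2Cl2, then AcOH, brings about aldol closure of C2 onto the C7 ketone and dehydration to allyl 2,4-dihydroxy-6-[[2-[(R)-2-[(tert-butyldimethylsilyl)oxy]propyl]-1,3-dioxolan-2-yl]methyl]benzoate F4. BnBr and K2CO3 in DMF benzylate both phenols to give 22.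

2. Step 19. The oxyphosphonium of the β-hydroxy ester may eliminate to the crotonate faster than the hindered carboxylate displaces it. The fallback moves the inversion to an alcohol that cannot eliminate towards a carbonyl; it sets out from acid 23 and alcohol 27 and returns at 33. Mitsunobu reaction of 23 with commercial (S)-pent-4-en-2-ol (PPh3, DIAD, toluene) gives (R)-pent-4-en-2-yl 2,4-bis(benzyloxy)-6-[[2-[(R)-2-[(tert-butyldimethylsilyl)oxy]propyl]-1,3-dioxolan-2-yl]methyl]benzoate F5. Cleavage of the alkene with OsO4 (cat.) and NaIO4 with 2,6-lutidine in dioxane/water gives (R)-4-oxobutan-2-yl 2,4-bis(benzyloxy)-6-[[2-[(R)-2-[(tert-butyldimethylsilyl)oxy]propyl]-1,3-dioxolan-2-yl]methyl]benzoate F6. Pinnick oxidation (NaClO2, NaH2PO4, 2-methyl-2-butene) gives (R)-3-[[2,4-bis(benzyloxy)-6-[[2-[(R)-2-[(tert-butyldimethylsilyl)oxy]propyl]-1,3-dioxolan-2-yl]methyl]benzoyl]oxy]butanoic acid F7. Esterification of F7 with 27 (EDC·HCl, DMAP, CH2Cl2) gives 33.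

3. Step 7. Pyridine may deprotonate the acid chloride 11 next to the ketal carbon, giving a ketene or opening the dioxolane by β-elimination, and O-acylation or double acylation of the chelated enolate may compete. The fallback forms the other C–C bond of the tricarbonyl unit with a simple acid chloride; it sets out from acid 8 and returns at 13. Acid 8 is condensed with Meldrum's acid (EDC·HCl, DMAP, CH2Cl2) to 5-[2-[2-[(R)-2-[(tert-butyldimethylsilyl)oxy]propyl]-1,3-dioxolan-2-yl]-1-hydroxyethylidene]-2,2-dimethyl-1,3-dioxane-4,6-dione F8. Heating F8 with allyl alcohol in toluene at 80 °C gives allyl 4-[2-[(R)-2-[(tert-butyldimethylsilyl)oxy]propyl]-1,3-dioxolan-2-yl]-3-oxobutanoate F9. The magnesium enolate of F9 (MgCl2, pyridine, CH2Cl2) is C-acylated with methyl malonyl chloride to give 1-allyl 5-methyl 2-[2-[2-[(R)-2-[(tert-butyldimethylsilyl)oxy]propyl]-1,3-dioxolan-2-yl]acetyl]-3-oxopentanedioate F10. DBU in toluene at 60 °C lactonises F10 onto the methyl ester, with loss of methanol, to give 13.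

**Further compounds**
F1 | step 11 | 2,2-dimethyl-6-(2-oxopropyl)-4H-1,3-dioxin-4-one | CC(=O)CC1=CC(=O)OC(C)(C)O1
F2 | step 11 | 6-[5-[2-[(R)-2-[(tert-butyldimethylsilyl)oxy]propyl]-1,3-dioxolan-2-yl]-2,4-dioxopentyl]-2,2-dimethyl-4H-1,3-dioxin-4-one | CC1(C)OC(=O)C=C(CC(=O)CC(=O)CC2(C[C@@H](C)O[Si](C)(C)C(C)(C)C)OCCO2)O1
F3 | step 11 | allyl 8-[2-[(R)-2-[(tert-butyldimethylsilyl)oxy]propyl]-1,3-dioxolan-2-yl]-3,5,7-trioxooctanoate | C=CCOC(=O)CC(=O)CC(=O)CC(=O)CC1(C[C@@H](C)O[Si](C)(C)C(C)(C)C)OCCO1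
F4 | step 11 | allyl 2,4-dihydroxy-6-[[2-[(R)-2-[(tert-butyldimethylsilyl)oxy]propyl]-1,3-dioxolan-2-yl]methyl]benzoate | C=CCOC(=O)c1c(O)cc(O)cc1CC1(C[C@@H](C)O[Si](C)(C)C(C)(C)C)OCCO1
F5 | step 19 | (R)-pent-4-en-2-yl 2,4-bis(benzyloxy)-6-[[2-[(R)-2-[(tert-butyldimethylsilyl)oxy]propyl]-1,3-dioxolan-2-yl]methyl]benzoate | C=CC[C@@H](C)OC(=O)c1c(OCc2ccccc2)cc(OCc2ccccc2)cc1CC1(C[C@@H](C)O[Si](C)(C)C(C)(C)C)OCCO1
F6 | step 19 | (R)-4-oxobutan-2-yl 2,4-bis(benzyloxy)-6-[[2-[(R)-2-[(tert-butyldimethylsilyl)oxy]propyl]-1,3-dioxolan-2-yl]methyl]benzoate | O=CC[C@@H](C)OC(=O)c1c(OCc2ccccc2)cc(OCc2ccccc2)cc1CC1(C[C@@H](C)O[Si](C)(C)C(C)(C)C)OCCO1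
F7 | step 19 | (R)-3-[[2,4-bis(benzyloxy)-6-[[2-[(R)-2-[(tert-butyldimethylsilyl)oxy]propyl]-1,3-dioxolan-2-yl]methyl]benzoyl]oxy]butanoic acid | OC(=O)C[C@@H](C)OC(=O)c1c(OCc2ccccc2)cc(OCc2ccccc2)cc1CC1(C[C@@H](C)O[Si](C)(C)C(C)(C)C)OCCO1
F8 | step 7 | 5-[2-[2-[(R)-2-[(tert-butyldimethylsilyl)oxy]propyl]-1,3-dioxolan-2-yl]-1-hydroxyethylidene]-2,2-dimethyl-1,3-dioxane-4,6-dione | CC1(C)OC(=O)C(=C(O)CC2(C[C@@H](C)O[Si](C)(C)C(C)(C)C)OCCO2)C(=O)O1
F9 | step 7 | allyl 4-[2-[(R)-2-[(tert-butyldimethylsilyl)oxy]propyl]-1,3-dioxolan-2-yl]-3-oxobutanoate | C=CCOC(=O)CC(=O)CC1(C[C@@H](C)O[Si](C)(C)C(C)(C)C)OCCO1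
F10 | step 7 | 1-allyl 5-methyl 2-[2-[2-[(R)-2-[(tert-butyldimethylsilyl)oxy]propyl]-1,3-dioxolan-2-yl]acetyl]-3-oxopentanedioate | C=CCOC(=O)C(C(=O)CC(=O)OC)C(=O)CC1(C[C@@H](C)O[Si](C)(C)C(C)(C)C)OCCO1
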